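**Plan**
- Retrosynthesis: remove the silyl ether on ring A, cut the B–C depside ester (ring B O4–CO of ring C), then open ring B itself at C1–C2 and C5–C6; last, cut the alkynoate ester on the ring A 4-oxygen.
- Enabling feature: ring B carries the carboxyl at C1, OCH3 at C2, oxygen at C4 and CH3 at C6. C2–C5 therefore map onto a 1,1-dimethoxy-3-silyloxybutadiene, and C1/C6 with carboxyl and methyl onto a but-2-ynoate.
- Forward: ring A (methyl orsellinate) is esterified at 4-OH with but-2-ynoic acid and silylated at 2-OH; ring B is then grown on this ynoate by cycloaddition and aromatisation, so the hindered A–B ester is made as an unhindered alkynoate.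
- Ring C (everninic acid, from methyl orsellinate) is attached to the new ring B phenol through a mixed anhydride, and the silyl ether is removed last.
- Stereochemistry: the target has no stereocentre and no stereogenic axis; the only selectivities are regiochemical (orientation of the cycloaddition, choice of phenol in the acylations).

Key step: step 4

Remark: the target is achiral, so the "single enantiomer" is the compound itself; methyl orsellinate, but-2-ynoic acid and 4,4-dimethoxybut-3-en-2-one are taken as purchasable.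

**Route**

Step 1
Reactants: 1 methyl orsellinate (methyl 2,4-dihydroxy-6-methylbenzoate); 2 but-2-ynoic acid
Product: 4 methyl 4-(but-2-ynoyloxy)-2-hydroxy-6-methylbenzoate, via O-acylisourea 3 (not isolated)
Conditions: DCC, DMAP (cat.), CH2Cl2, 0 °C
Reagents that add atoms: none
Why: Steglich esterification through O-acylisourea 3; the 2-OH is hydrogen-bonded to the neighbouring ester carbonyl, so one equivalent of activated acid at 0 °C with little DMAP should acylate only the free 4-OH and leave the ynoate unisomerised.

Step 2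
Reactants: 4 methyl 4-(but-2-ynoyloxy)-2-hydroxy-6-methylbenzoate
Product: 5 methyl 4-(but-2-ynoyloxy)-2-(tert-butyldimethylsilyloxy)-6-methylbenzoate
Conditions: TBSOTf, 2,6-lutidine, CH2Cl2, 0 °C
Reagents that add atoms: tert-butyldimethylsilyl trifluoromethanesulfonate, CC(C)(C)[Si](C)(C)OS(=O)(=O)C(F)(F)F
Why: O-silylation of a chelated phenol with a silyl triflate and a hindered, non-nucleophilic base, which should not attack the electrophilic aryl ynoate; the silyl ether removes the one acidic proton that would quench the ketene acetal diene in step 4.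

Step 3
Reactants: 6 4,4-dimethoxybut-3-en-2-one
Product: 7 1,1-dimethoxy-3-(trimethylsilyloxy)buta-1,3-diene
Conditions: TMSCl, Et3N, ZnCl2 (cat.), toluene, 40 °C; distillation
Reagents that add atoms: chlorotrimethylsilane, C[Si](C)(C)Cl
Why: soft enolisation and O-silylation of a methyl ketone, the standard preparation of this cross-conjugated ketene acetal silyl enol ether; only the CH3 group can be deprotonated, so a single diene should form.

Step 4
Reactants: 5 methyl 4-(but-2-ynoyloxy)-2-(tert-butyldimethylsilyloxy)-6-methylbenzoate; 7 1,1-dimethoxy-3-(trimethylsilyloxy)buta-1,3-diene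
Product: 10 methyl 2-(tert-butyldimethylsilyloxy)-4-[(4-hydroxy-2-methoxy-6-methylbenzoyl)oxy]-6-methylbenzoate, via cyclohexadiene cycloadduct 8 (not isolated), via aryl trimethylsilyl ether 9 (not isolated)
Conditions: 7 (3 equiv), toluene, 110 °C, sealed tube; then 5% aq. citric acid, THF, rt
Reagents that add atoms: none
Why: The CH2 terminus of diene 7, which receives electron density from all three oxygen donors, bonds to the methyl-bearing β-carbon of the ynoate in 5 while the ketene acetal carbon bonds to the α-carbon, in a concerted but strongly asynchronous Diels–Alder reaction that forms C5–C6 and C1–C2 of ring B. This is the established benzannulation of 1,1-dialkoxy-3-silyloxybutadienes with acetylenic esters, applied here to an aryl 2-alkynoate. Ring B closes as a six-membered carbocycle by [4+2] cycloaddition; the cyclohexa-1,4-diene 8 then loses methanol by 1,4-elimination (OCH3 from C2, H from C5) to become aromatic, and mild aqueous acid cleaves only the trimethylsilyl ether of 9. No stereocentre is created. The step needs a single regiochemistry, and the matched polarisation of the partners (largest HOMO coefficient at the diene CH2, largest LUMO coefficient at the ynoate β-carbon) should secure it, placing OCH3 ortho and OH para to the carboxyl. The electron-poor aryl ester makes the β-methyl ynoate a better dienophile than an alkyl ester, and the TBS ether on ring A keeps acidic protons away from the acid-labile diene while surviving the work-up.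

Step 5
Reactants: 1 methyl orsellinate
Product: 11 methyl everninate (methyl 2-hydroxy-4-methoxy-6-methylbenzoate)
Conditions: MeI, K2CO3, acetone, rt
Reagents that add atoms: iodomethane, CI
Why: Williamson ether synthesis using the same chelation as step 1; with one equivalent of base and MeI the more acidic, unchelated 4-OH should be methylated and the 2-OH left free.

Step 6
Reactants: 11 methyl everninate
Product: 12 everninic acid (2-hydroxy-4-methoxy-6-methylbenzoic acid)
Conditions: KOH, DMSO–H2O, 90 °C; then 2 M HCl, 0 °C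
Reagents that add atoms: potassium hydroxide, [K+].[OH-]
Why: saponification of a hindered salicylate-type ester, which needs hot alkali but is standard for orsellinates, with cold acidification to avoid decarboxylation of the β-resorcylic acid.

Step 7
Reactants: 10 methyl 2-(tert-butyldimethylsilyloxy)-4-[(4-hydroxy-2-methoxy-6-methylbenzoyl)oxy]-6-methylbenzoate; 12 everninic acid
Product: 14 methyl 2-(tert-butyldimethylsilyloxy)-4-({4-[(2-hydroxy-4-methoxy-6-methylbenzoyl)oxy]-2-methoxy-6-methylbenzoyl}oxy)-6-methylbenzoate, via mixed trifluoroacetic anhydride 13 (not isolated)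
Conditions: (CF3CO)2O, toluene, rt
Reagents that add atoms: none
Why: mixed-anhydride esterification as used for depsides; TFAA converts 12 into the aroyl trifluoroacetate 13, whose electron-rich aroyl group is transferred to the only free phenol of 10, while the chelated 2-OH of the acid does not react and any aryl trifluoroacetate is lost on aqueous work-up.

Step 8
Reactants: 14 methyl 2-(tert-butyldimethylsilyloxy)-4-({4-[(2-hydroxy-4-methoxy-6-methylbenzoyl)oxy]-2-methoxy-6-methylbenzoyl}oxy)-6-methylbenzoate
Product: 15 methyl 2-hydroxy-4-({4-[(2-hydroxy-4-methoxy-6-methylbenzoyl)oxy]-2-methoxy-6-methylbenzoyl}oxy)-6-methylbenzoate (target)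
Conditions: HF·pyridine, THF, 0 °C to rt
Reagents that add atoms: none
Why: fluoride-mediated cleavage of an aryl silyl ether under acidic, weakly nucleophilic conditions, which should spare the methyl ester and both hindered depside esters.

**Compound list**
1 | methyl orsellinate (methyl 2,4-dihydroxy-6-methylbenzoate) | COC(=O)c1c(C)cc(O)cc1O | starting material
2 | but-2-ynoic acid | CC#CC(=O)O | starting material
3 | O-(but-2-ynoyl)-N,N'-dicyclohexylisourea | CC#CC(=O)OC(=NC1CCCCC1)NC1CCCCC1 | intermediate (not isolated)
4 | methyl 4-(but-2-ynoyloxy)-2-hydroxy-6-methylbenzoate | COC(=O)c1c(C)cc(OC(=O)C#CC)cc1O | intermediate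
5 | methyl 4-(but-2-ynoyloxy)-2-(tert-butyldimethylsilyloxy)-6-methylbenzoate | COC(=O)c1c(C)cc(OC(=O)C#CC)cc1O[Si](C)(C)C(C)(C)C | intermediate
6 | 4,4-dimethoxybut-3-en-2-one | CC(=O)C=C(OC)OC | starting material
7 | 1,1-dimethoxy-3-(trimethylsilyloxy)buta-1,3-diene | COC(OC)=CC(=C)O[Si](C)(C)C | intermediate
8 | methyl 2-(tert-butyldimethylsilyloxy)-4-{[6,6-dimethoxy-2-methyl-4-(trimethylsilyloxy)cyclohexa-1,4-diene-1-carbonyl]oxy}-6-methylbenzoate | COC(=O)c1c(C)cc(OC(=O)C2=C(C)CC(O[Si](C)(C)C)=CC2(OC)OC)cc1O[Si](C)(C)C(C)(C)C | intermediate (not isolated)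
9 | methyl 2-(tert-butyldimethylsilyloxy)-4-{[2-methoxy-6-methyl-4-(trimethylsilyloxy)benzoyl]oxy}-6-methylbenzoate | COC(=O)c1c(C)cc(OC(=O)c2c(C)cc(O[Si](C)(C)C)cc2OC)cc1O[Si](C)(C)C(C)(C)C | intermediate (not isolated)
10 | methyl 2-(tert-butyldimethylsilyloxy)-4-[(4-hydroxy-2-methoxy-6-methylbenzoyl)oxy]-6-methylbenzoate | COC(=O)c1c(C)cc(OC(=O)c2c(C)cc(O)cc2OC)cc1O[Si](C)(C)C(C)(C)C | intermediate
11 | methyl everninate (methyl 2-hydroxy-4-methoxy-6-methylbenzoate) | COC(=O)c1c(C)cc(OC)cc1O | intermediate
12 | everninic acid (2-hydroxy-4-methoxy-6-methylbenzoic acid) | COc1cc(C)c(C(=O)O)c(O)c1 | intermediate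
13 | 2-hydroxy-4-methoxy-6-methylbenzoic trifluoroacetic anhydride | COc1cc(C)c(C(=O)OC(=O)C(F)(F)F)c(O)c1 | intermediate (not isolated)
14 | methyl 2-(tert-butyldimethylsilyloxy)-4-({4-[(2-hydroxy-4-methoxy-6-methylbenzoyl)oxy]-2-methoxy-6-methylbenzoyl}oxy)-6-methylbenzoate | COC(=O)c1c(C)cc(OC(=O)c2c(C)cc(OC(=O)c3c(C)cc(OC)cc3O)cc2OC)cc1O[Si](C)(C)C(C)(C)C | intermediate
15 | methyl 2-hydroxy-4-({4-[(2-hydroxy-4-methoxy-6-methylbenzoyl)oxy]-2-methoxy-6-methylbenzoyl}oxy)-6-methylbenzoate | COC(=O)c1c(C)cc(OC(=O)c2c(C)cc(OC(=O)c3c(C)cc(OC)cc3O)cc2OC)cc1O | target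

**Step count**
Total steps: 8. Longest linear sequence: 5 steps (steps 1, 2, 4, 7, 8 from methyl orsellinate); steps 3 and 5–6 are side branches.

**Steps most likely to fail**

Step 4. The β-methyl ynoate may react too slowly at temperatures the diene survives, so that oligomerisation or hydrolysis of the diene outruns the cycloaddition; attack of the diene at the aryl ester could erode material further. The fallback keeps the benzannulation but moves it to a simple alkyl ynoate, the documented substrate class, where excess reagents and modest conversion are affordable; both depside esters are then made by mixed-anhydride coupling. It sets out from 2 (with 7) and comes back at 15. Acid 2 is O-alkylated (BnBr, K2CO3, DMF) to benzyl but-2-ynoate F1. F1 is heated neat with excess 7 and gives, through benzyl 6,6-dimethoxy-2-methyl-4-(trimethylsilyloxy)cyclohexa-1,4-diene-1-carboxylate F2 and benzyl 2-methoxy-6-methyl-4-(trimethylsilyloxy)benzoate F3 and after mild acid work-up, benzyl 4-hydroxy-2-methoxy-6-methylbenzoate F4. F4 is acylated with 12 and TFAA in toluene (through 13) to benzyl 4-[(2-hydroxy-4-methoxy-6-methylbenzoyl)oxy]-2-methoxy-6-methylbenzoate F5. Hydrogenolysis (H2, Pd/C, EtOAc) gives 4-[(2-hydroxy-4-methoxy-6-methylbenzoyl)oxy]-2-methoxy-6-methylbenzoic acid F6. TFAA converts F6 into 4-[(2-hydroxy-4-methoxy-6-methylbenzoyl)oxy]-2-methoxy-6-methylbenzoic trifluoroacetic anhydride F7, which should acylate methyl orsellinate 1 only at its unchelated 4-OH and give 15 directly.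

Step 7. The mixed anhydride may acylate the deactivated ring B phenol only slowly, while the trifluoroacetic acid set free attacks the aryl silyl ether or the phenol is capped as its trifluoroacetate. The fallback replaces the acid-mediated coupling by a carbodiimide coupling of an O-benzyl acid under basic catalysis. It sets out from 11 and comes back at 14. Ester 11 is benzylated at the chelated 2-OH (BnBr, K2CO3, DMF, 70 °C) to methyl 2-(benzyloxy)-4-methoxy-6-methylbenzoate F8, which is saponified (KOH, DMSO–H2O, 100 °C) to 2-(benzyloxy)-4-methoxy-6-methylbenzoic acid F9. DCC/DMAP in CH2Cl2 activates F9 as O-[2-(benzyloxy)-4-methoxy-6-methylbenzoyl]-N,N'-dicyclohexylisourea F10, which acylates 10 to methyl 4-[(4-{[2-(benzyloxy)-4-methoxy-6-methylbenzoyl]oxy}-2-methoxy-6-methylbenzoyl)oxy]-2-(tert-butyldimethylsilyloxy)-6-methylbenzoate F11. Hydrogenolysis (H2, Pd/C, EtOAc) removes the benzyl ether and gives 14.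

Step 1. Acylation may spread to the chelated 2-OH or to both phenols, and the nucleophilic catalyst may consume the activated ynoic acid before the phenol reacts. The fallback replaces chelation control by protecting-group control, so that a single phenol is free when the ynoate is introduced and an excess of activated acid can be used. It sets out from 1 and comes back at 5. Selective benzylation of the unchelated phenol (BnBr, K2CO3, acetone) gives methyl 4-(benzyloxy)-2-hydroxy-6-methylbenzoate F12. Silylation (TBSOTf, 2,6-lutidine) gives methyl 4-(benzyloxy)-2-(tert-butyldimethylsilyloxy)-6-methylbenzoate F13. Hydrogenolysis (H2, Pd/C, EtOAc) gives methyl 2-(tert-butyldimethylsilyloxy)-4-hydroxy-6-methylbenzoate F14, which is esterified with 2 (DCC, DMAP, through 3) to give 5.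

**Further compounds**
F1 | step 4 | benzyl but-2-ynoate | CC#CC(=O)OCc1ccccc1
F2 | step 4 | benzyl 6,6-dimethoxy-2-methyl-4-(trimethylsilyloxy)cyclohexa-1,4-diene-1-carboxylate | COC1(OC)C=C(O[Si](C)(C)C)CC(C)=C1C(=O)OCc1ccccc1
F3 | step 4 | benzyl 2-methoxy-6-methyl-4-(trimethylsilyloxy)benzoate | COc1cc(O[Si](C)(C)C)cc(C)c1C(=O)OCc1ccccc1
F4 | step 4 | benzyl 4-hydroxy-2-methoxy-6-methylbenzoate | COc1cc(O)cc(C)c1C(=O)OCc1ccccc1
F5 | step 4 | benzyl 4-[(2-hydroxy-4-methoxy-6-methylbenzoyl)oxy]-2-methoxy-6-methylbenzoate | COc1cc(C)c(C(=O)Oc2cc(C)c(C(=O)OCc3ccccc3)c(OC)c2)c(O)c1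
F6 | step 4 | 4-[(2-hydroxy-4-methoxy-6-methylbenzoyl)oxy]-2-methoxy-6-methylbenzoic acid | COc1cc(C)c(C(=O)Oc2cc(C)c(C(=O)O)c(OC)c2)c(O)c1
F7 | step 4 | 4-[(2-hydroxy-4-methoxy-6-methylbenzoyl)oxy]-2-methoxy-6-methylbenzoic trifluoroacetic anhydride | COc1cc(C)c(C(=O)Oc2cc(C)c(C(=O)OC(=O)C(F)(F)F)c(OC)c2)c(O)c1
F8 | step 7 | methyl 2-(benzyloxy)-4-methoxy-6-methylbenzoate | COC(=O)c1c(C)cc(OC)cc1OCc1ccccc1
F9 | step 7 | 2-(benzyloxy)-4-methoxy-6-methylbenzoic acid | COc1cc(C)c(C(=O)O)c(OCc2ccccc2)c1
F10 | step 7 | O-[2-(benzyloxy)-4-methoxy-6-methylbenzoyl]-N,N'-dicyclohexylisourea | COc1cc(C)c(C(=O)OC(=NC2CCCCC2)NC2CCCCC2)c(OCc2ccccc2)c1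
F11 | step 7 | methyl 4-[(4-{[2-(benzyloxy)-4-methoxy-6-methylbenzoyl]oxy}-2-methoxy-6-methylbenzoyl)oxy]-2-(tert-butyldimethylsilyloxy)-6-methylbenzoate | COC(=O)c1c(C)cc(OC(=O)c2c(C)cc(OC(=O)c3c(C)cc(OC)cc3OCc3ccccc3)cc2OC)cc1O[Si](C)(C)C(C)(C)C
F12 | step 1 | methyl 4-(benzyloxy)-2-hydroxy-6-methylbenzoate | COC(=O)c1c(C)cc(OCc2ccccc2)cc1O
F13 | step 1 | methyl 4-(benzyloxy)-2-(tert-butyldimethylsilyloxy)-6-methylbenzoate | COC(=O)c1c(C)cc(OCc2ccccc2)cc1O[Si](C)(C)C(C)(C)C
F14 | step 1 | methyl 2-(tert-butyldimethylsilyloxy)-4-hydroxy-6-methylbenzoate | COC(=O)c1c(C)cc(O)cc1O[Si](C)(C)C(C)(C)C
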